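The whole route rests on disconnecting the dihydrofuran of the C/D phenylcoumaran at its aryl–oxygen bond, O1–C7a. In the key step the C2 alkoxide of an open-chain 1,2-diarylpropane-1,3-diol displaces fluoride from C7a of ring D by intramolecular SNAr. This exploits the fact that C7a is para to C5, the carbon that carries the propenal: held at the nitrile level, that substituent activates C7a–F and later becomes the enal. C2 and C3 are set beforehand by an Evans syn-aldol, so closure delivers the trans-(2R,3S) ring directly. The two erythro β-O-4 units are then grown from the phenols by iterative imide anti-aldol/reduction.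

Key step: step 9

Remark 1 (numbering): rings A–D run from the guaiacyl end to the benzofuran; the dihydrobenzofuran is numbered O1, C2, C3, C3a–C7a; C7/C8/C9 are the side-chain carbons of units A and B.
Remark 2 (assumption): with aryloxyacetyl imides the Mg-catalysed anti-aldol is assumed to keep the facial sense known for N-acyl oxazolidinones (chelated Z-enolate, attack anti to benzyl). The chloroacetyl imide 17 is taken as purchasable; otherwise it is one acylation from (S)-4-benzyloxazolidin-2-one.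

Step 1
Reactants: 1 4-hydroxy-3-methoxybenzonitrile; 2 allyl bromide
Product: 3 4-(allyloxy)-3-methoxybenzonitrile
Conditions: K2CO3, acetone, reflux
Reagents that add atoms: none
Why: Williamson etherification of the phenoxide with a primary allylic bromide (SN2).

Step 2
Reactants: 3 4-(allyloxy)-3-methoxybenzonitrile
Product: 4 3-allyl-4-hydroxy-5-methoxybenzonitrile
Conditions: N,N-diethylaniline, 200 °C
Reagents that add atoms: none
Why: Aromatic Claisen rearrangement ([3,3]); the only free ortho position takes the allyl group and tautomerisation restores the phenol.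

Step 3
Reactants: 4 3-allyl-4-hydroxy-5-methoxybenzonitrile
Product: 6 3-allyl-4-fluoro-5-methoxybenzonitrile, via aryl fluorosulfonate 5 (not isolated)
Conditions: SO2F2 (1 atm), Me4NF (anhydrous, 3 equiv), DMF, rt → 80 °C
Reagents that add atoms: sulfuryl fluoride O=S(=O)(F)F (sulfonyl group of 5); tetramethylammonium fluoride C[N+](C)(C)C.[F-]
Why: Deoxyfluorination of a phenol through its fluorosulfonate: fluoride displaces fluorosulfate at the ipso carbon (SNAr), which the para nitrile strongly favours.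

Step 4
Reactants: 6 3-allyl-4-fluoro-5-methoxybenzonitrile
Product: 7 2-(5-cyano-2-fluoro-3-methoxyphenyl)acetic acid
Conditions: RuCl3·xH2O (cat.), NaIO4, MeCN/EtOAc/H2O, rt
Reagents that add atoms: sodium periodate [Na+].[O-]I(=O)(=O)=O; water O
Why: RuO4-catalysed oxidative cleavage of the terminal alkene to the one-carbon-shorter acid; the fluoro/cyano-deactivated ring should resist RuO4.

Step 5
Reactants: 7 2-(5-cyano-2-fluoro-3-methoxyphenyl)acetic acid; 8 (R)-4-benzyloxazolidin-2-one
Product: 10 (R)-4-benzyl-3-[2-(5-cyano-2-fluoro-3-methoxyphenyl)acetyl]oxazolidin-2-one, via mixed pivalic anhydride 9 (not isolated)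
Conditions: PivCl, Et3N, THF, −20 °C; then 8, LiCl, rt
Reagents that add atoms: pivaloyl chloride CC(C)(C)C(=O)Cl (acyl group of 9 only)
Why: N-acylation of the Evans oxazolidinone through the mixed anhydride (LiCl/Et3N protocol), attack occurring at the unhindered arylacetyl carbonyl.

Step 6
Reactants: 10 (R)-arylacetyl imide; 11 4-formyl-2,6-dimethoxyphenyl acetate (syringaldehyde acetate)
Product: 13 (R)-4-benzyl-3-[(2R,3R)-3-(4-acetoxy-3,5-dimethoxyphenyl)-2-(5-cyano-2-fluoro-3-methoxyphenyl)-3-hydroxypropanoyl]oxazolidin-2-one, via Z-boron enolate 12 (not isolated)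
Conditions: n-Bu2BOTf, i-Pr2NEt, CH2Cl2, 0 °C; 11, −78 → 0 °C; then pH 7 buffer, MeOH, H2O2, 0 °C
Reagents that add atoms: dibutylboron triflate CCCCB(CCCC)OS(=O)(=O)C(F)(F)F (boron of 12 only)
Why: Evans syn-aldol: the Z-boron enolate reacts through a Zimmerman–Traxler chair with the auxiliary dipole opposed, so the (R)-benzyl group selects the enolate face and sets the (2R,3R) syn pair that becomes C3 and C2.

Step 7
Reactants: 13 syn-aldol adduct
Product: 14 3-[(2S,3R)-1,3-dihydroxy-3-(4-hydroxy-3,5-dimethoxyphenyl)propan-2-yl]-4-fluoro-5-methoxybenzonitrile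
Conditions: LiBH4, THF, H2O (1 equiv), 0 °C → rt
Reagents that add atoms: none
Why: Reductive cleavage of the imide to the primary alcohol, with the phenolic acetate reduced off in the same pot; the nitrile is inert to borohydride and no stereocentre is touched.

Step 8
Reactants: 14 triol
Product: 15 4-fluoro-3-[(2S,3R)-3-hydroxy-3-(4-hydroxy-3,5-dimethoxyphenyl)-1-(trityloxy)propan-2-yl]-5-methoxybenzonitrile
Conditions: TrCl, Et3N, DMAP (cat.), CH2Cl2, rt
Reagents that add atoms: trityl chloride ClC(c1ccccc1)(c2ccccc2)c3ccccc3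
Why: Tritylation is selective for the primary hydroxyl on steric grounds, and a trityl ether cannot migrate to the neighbouring alkoxide in step 9.

Step 9
Reactants: 15 trityl ether
Product: 16 (2R,3S)-2-(4-hydroxy-3,5-dimethoxyphenyl)-7-methoxy-3-[(trityloxy)methyl]-2,3-dihydrobenzofuran-5-carbonitrile
Conditions: NaH (2.5 equiv), DMF, 0 °C → rt; then aq. NH4Cl
Reagents that add atoms: none
Why: The C2 sodium alkoxide attacks C7a of ring D ipso to fluorine, the charge of the σ-adduct is delocalised onto the para nitrile at C5, and loss of fluoride restores aromaticity (addition–elimination SNAr). The closest known reaction type is the base-mediated cyclisation of 2-(2-fluoroaryl)ethanols bearing a para acceptor to 2,3-dihydrobenzofurans. The ring O1–C2–C3–C3a–C7a closes in a 5-exo mode at the aromatic carbon, the two-carbon tether holding the alkoxide over C7a. No stereocentre is made or broken: C2 (its C–O bond is retained) and C3 come unchanged from the syn-aldol, and the syn relation maps onto the trans-(2R,3S) ring, which is also the more stable isomer. The step needs the secondary alkoxide to react in preference to the primary oxygen, which the trityl ether secures, and C–F to react in preference to C–OMe, which is secured because fluoride is the only nucleofuge para to the nitrile; the hindered ring-C phenoxide is a poor intermolecular competitor.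

Step 10
Reactants: 16 core phenol; 17 (S)-4-benzyl-3-(chloroacetyl)oxazolidin-2-one
Product: 18 (2R,3S)-2-{4-[2-((S)-4-benzyl-2-oxooxazolidin-3-yl)-2-oxoethoxy]-3,5-dimethoxyphenyl}-7-methoxy-3-[(trityloxy)methyl]-2,3-dihydrobenzofuran-5-carbonitrile
Conditions: K2CO3, NaI (cat.), acetone, 40 °C
Reagents that add atoms: none
Why: Williamson etherification of the phenoxide with the α-chloro imide, accelerated by in situ Finkelstein exchange; SN2 at CH2 should outrun attack at the imide carbonyl.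

Step 11
Reactants: 18 core aryloxyacetyl imide; 11 4-formyl-2,6-dimethoxyphenyl acetate
Product: 20 (S)-4-benzyl-3-[(2R,3R)-3-(4-acetoxy-3,5-dimethoxyphenyl)-2-{4-[(2R,3S)-5-cyano-3-(hydroxymethyl)-7-methoxy-2,3-dihydrobenzofuran-2-yl]-2,6-dimethoxyphenoxy}-3-hydroxypropanoyl]oxazolidin-2-one, via O-TMS aldol adduct 19 (not isolated)
Conditions: MgCl2 (20 mol %), Et3N, TMSCl, EtOAc, rt; then TFA, MeOH/CH2Cl2, 0 °C
Reagents that add atoms: chlorotrimethylsilane C[Si](C)(C)Cl (silyl group of 19 only)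
Why: Mg-halide-catalysed direct anti-aldol of an N-acyl oxazolidinone with an aromatic aldehyde: the chelated Z-magnesium enolate adds anti to the (S)-benzyl group through a boat-like transition state and TMSCl traps the aldolate, setting (2R,3R), the erythro pattern of unit B; acid methanolysis then removes the TMS and trityl ethers.

Step 12
Reactants: 20 anti-aldol adduct
Product: 21 (2R,3S)-2-{4-[((1R,2S)-1,3-dihydroxy-1-(4-hydroxy-3,5-dimethoxyphenyl)propan-2-yl)oxy]-3,5-dimethoxyphenyl}-3-(hydroxymethyl)-7-methoxy-2,3-dihydrobenzofuran-5-carbonitrile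
Conditions: LiBH4, THF, H2O (1 equiv), 0 °C
Reagents that add atoms: none
Why: Reductive removal of the auxiliary gives the erythro (7R,8S) diol of unit B and the acetate on the ring-B phenol is reduced off in the same operation; the nitrile survives.

Step 13
Reactants: 21 phenolic triol; 17 (S)-4-benzyl-3-(chloroacetyl)oxazolidin-2-one
Product: 22 aryloxyacetyl imide of 21 (the ring-B phenol oxygen carries CH2C(=O)–[(S)-4-benzyl-2-oxooxazolidin-3-yl]; all three aliphatic hydroxyls free)
Conditions: K2CO3, NaI (cat.), DMF, rt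
Reagents that add atoms: none
Why: Phenoxide-selective Williamson etherification; carbonate does not deprotonate the aliphatic hydroxyls.

Step 14
Reactants: 22 imide; 23 4-formyl-2-methoxyphenyl acetate (vanillin acetate)
Product: 26 anti-aldol adduct of 22 and 23 ((2R,3R)-3-(4-acetoxy-3-methoxyphenyl)-3-hydroxy-2-aryloxypropanoyl imide; the remainder as in 22), via tris-TMS ether 24 (not isolated), via tetrakis-TMS aldol adduct 25 (not isolated)
Conditions: TMSCl (excess), Et3N, EtOAc, rt; then MgCl2 (20 mol %), 23, rt; then 1 M HCl, THF, 0 °C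
Reagents that add atoms: chlorotrimethylsilane C[Si](C)(C)Cl (silyl groups of 24 and 25 only)
Why: The same Mg-catalysed anti-aldol: excess TMSCl/Et3N first masks the three hydroxyls as TMS ethers, the (S)-auxiliary sets the erythro (7R,8S) pattern of unit A, and aqueous acid removes all silyl groups.

Step 15
Reactants: 26 anti-aldol adduct
Product: 27 nitrile hexaol (the target with C≡N in place of the CH=CH–CHO group at C5 of ring D)
Conditions: LiBH4, THF, H2O (1 equiv), 0 °C → rt
Reagents that add atoms: none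
Why: Reductive cleavage of the imide to the unit-A 1,3-diol with concurrent reduction of the phenolic acetate; the nitrile is untouched.

Step 16
Reactants: 27 nitrile hexaol
Product: 29 aldehyde (the target with CHO in place of the CH=CH–CHO group at C5 of ring D), via aldimine 28 (not isolated)
Conditions: DIBAL-H (excess), THF/CH2Cl2, −78 → −20 °C; then aq. Rochelle salt, rt
Reagents that add atoms: water O
Why: DIBAL-H partial reduction of the aryl nitrile to the N-aluminated aldimine, hydrolysed to the aldehyde on work-up; the six hydroxyls only consume reagent as inert aluminium alkoxides.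

Step 17
Reactants: 29 aldehyde; 30 (triphenylphosphoranylidene)acetaldehyde
Product: 31 CNP0192639.1 (target)
Conditions: THF/toluene, 70 °C
Reagents that add atoms: none
Why: Wittig olefination with the stabilised formylmethylene ylide should give the (E)-enal and tolerates the free phenol and alcohols.

Compound list
1 | 4-hydroxy-3-methoxybenzonitrile | N#Cc1ccc(O)c(OC)c1 | starting material
2 | allyl bromide | C=CCBr | starting material
3 | 4-(allyloxy)-3-methoxybenzonitrile | N#Cc1ccc(OCC=C)c(OC)c1 | intermediate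
4 | 3-allyl-4-hydroxy-5-methoxybenzonitrile | N#Cc1cc(CC=C)c(O)c(OC)c1 | intermediate
5 | 2-allyl-4-cyano-6-methoxyphenyl fluorosulfonate | N#Cc1cc(CC=C)c(OS(=O)(=O)F)c(OC)c1 | intermediate (not isolated)
6 | 3-allyl-4-fluoro-5-methoxybenzonitrile | N#Cc1cc(CC=C)c(F)c(OC)c1 | intermediate
7 | 2-(5-cyano-2-fluoro-3-methoxyphenyl)acetic acid | N#Cc1cc(CC(=O)O)c(F)c(OC)c1 | intermediate
8 | (R)-4-benzyloxazolidin-2-one | O=C1N[C@H](Cc2ccccc2)CO1 | starting material
9 | mixed anhydride of 7 with pivalic acid | N#Cc1cc(CC(=O)OC(=O)C(C)(C)C)c(F)c(OC)c1 | intermediate (not isolated)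
10 | (R)-4-benzyl-3-[2-(5-cyano-2-fluoro-3-methoxyphenyl)acetyl]oxazolidin-2-one | N#Cc1cc(CC(=O)N2[C@H](Cc3ccccc3)COC2=O)c(F)c(OC)c1 | intermediate
11 | 4-formyl-2,6-dimethoxyphenyl acetate | CC(=O)Oc1c(OC)cc(C=O)cc1OC | starting material
12 | (Z)-dibutylboron enolate of 10 | CCCCB(CCCC)O/C(=C\c1cc(C#N)cc(OC)c1F)N2[C@H](Cc3ccccc3)COC2=O | intermediate (not isolated)
13 | (R)-4-benzyl-3-[(2R,3R)-3-(4-acetoxy-3,5-dimethoxyphenyl)-2-(5-cyano-2-fluoro-3-methoxyphenyl)-3-hydroxypropanoyl]oxazolidin-2-one | CC(=O)Oc1c(OC)cc(cc1OC)[C@H](O)[C@@H](c2cc(C#N)cc(OC)c2F)C(=O)N3[C@H](Cc4ccccc4)COC3=O | intermediate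
14 | 3-[(2S,3R)-1,3-dihydroxy-3-(4-hydroxy-3,5-dimethoxyphenyl)propan-2-yl]-4-fluoro-5-methoxybenzonitrile | Oc1c(OC)cc(cc1OC)[C@H](O)[C@@H](c2cc(C#N)cc(OC)c2F)CO | intermediate
15 | 4-fluoro-3-[(2S,3R)-3-hydroxy-3-(4-hydroxy-3,5-dimethoxyphenyl)-1-(trityloxy)propan-2-yl]-5-methoxybenzonitrile | Oc1c(OC)cc(cc1OC)[C@H](O)[C@@H](c2cc(C#N)cc(OC)c2F)COC(c3ccccc3)(c4ccccc4)c5ccccc5 | intermediate
16 | (2R,3S)-2-(4-hydroxy-3,5-dimethoxyphenyl)-7-methoxy-3-[(trityloxy)methyl]-2,3-dihydrobenzofuran-5-carbonitrile | Oc1c(OC)cc(cc1OC)[C@@H]2Oc3c(OC)cc(C#N)cc3[C@H]2COC(c4ccccc4)(c5ccccc5)c6ccccc6 | intermediate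
17 | (S)-4-benzyl-3-(chloroacetyl)oxazolidin-2-one | ClCC(=O)N1[C@@H](Cc2ccccc2)COC1=O | starting material
18 | core aryloxyacetyl (S)-imide | O=C(COc1c(OC)cc(cc1OC)[C@@H]2Oc3c(OC)cc(C#N)cc3[C@H]2COC(c4ccccc4)(c5ccccc5)c6ccccc6)N7[C@@H](Cc8ccccc8)COC7=O | intermediate
19 | O-TMS anti-aldol adduct (trityl ether still in place) | CC(=O)Oc1c(OC)cc(cc1OC)[C@@H](O[Si](C)(C)C)[C@H](C(=O)N2[C@@H](Cc3ccccc3)COC2=O)Oc4c(OC)cc(cc4OC)[C@@H]5Oc6c(OC)cc(C#N)cc6[C@H]5COC(c7ccccc7)(c8ccccc8)c9ccccc9 | intermediate (not isolated)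
20 | anti-aldol adduct of unit B (free 7-OH and core CH2OH) | CC(=O)Oc1c(OC)cc(cc1OC)[C@@H](O)[C@H](C(=O)N2[C@@H](Cc3ccccc3)COC2=O)Oc4c(OC)cc(cc4OC)[C@@H]5Oc6c(OC)cc(C#N)cc6[C@H]5CO | intermediate
21 | B–C–D phenolic triol nitrile (erythro 7R,8S unit B) | Oc1c(OC)cc(cc1OC)[C@@H](O)[C@H](CO)Oc4c(OC)cc(cc4OC)[C@@H]5Oc6c(OC)cc(C#N)cc6[C@H]5CO | intermediate
22 | aryloxyacetyl (S)-imide of 21 | O=C(COc1c(OC)cc(cc1OC)[C@@H](O)[C@H](CO)Oc4c(OC)cc(cc4OC)[C@@H]5Oc6c(OC)cc(C#N)cc6[C@H]5CO)N2[C@@H](Cc3ccccc3)COC2=O | intermediate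
23 | 4-formyl-2-methoxyphenyl acetate | CC(=O)Oc1ccc(C=O)cc1OC | starting material
24 | tris-TMS ether of 22 | O=C(COc1c(OC)cc(cc1OC)[C@@H](O[Si](C)(C)C)[C@H](CO[Si](C)(C)C)Oc4c(OC)cc(cc4OC)[C@@H]5Oc6c(OC)cc(C#N)cc6[C@H]5CO[Si](C)(C)C)N2[C@@H](Cc3ccccc3)COC2=O | intermediate (not isolated)
25 | tetrakis-TMS anti-aldol adduct | CC(=O)Oc1ccc(cc1OC)[C@@H](O[Si](C)(C)C)[C@H](C(=O)N2[C@@H](Cc3ccccc3)COC2=O)Oc4c(OC)cc(cc4OC)[C@@H](O[Si](C)(C)C)[C@H](CO[Si](C)(C)C)Oc5c(OC)cc(cc5OC)[C@@H]6Oc7c(OC)cc(C#N)cc7[C@H]6CO[Si](C)(C)C | intermediate (not isolated)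
26 | anti-aldol adduct of unit A | CC(=O)Oc1ccc(cc1OC)[C@@H](O)[C@H](C(=O)N2[C@@H](Cc3ccccc3)COC2=O)Oc4c(OC)cc(cc4OC)[C@@H](O)[C@H](CO)Oc5c(OC)cc(cc5OC)[C@@H]6Oc7c(OC)cc(C#N)cc7[C@H]6CO | intermediate
27 | nitrile hexaol | Oc1ccc(cc1OC)[C@@H](O)[C@H](CO)Oc4c(OC)cc(cc4OC)[C@@H](O)[C@H](CO)Oc5c(OC)cc(cc5OC)[C@@H]6Oc7c(OC)cc(C#N)cc7[C@H]6CO | intermediate
28 | aldimine of 29 (formed as its aluminium complex, written as the free imine) | Oc1ccc(cc1OC)[C@@H](O)[C@H](CO)Oc4c(OC)cc(cc4OC)[C@@H](O)[C@H](CO)Oc5c(OC)cc(cc5OC)[C@@H]6Oc7c(OC)cc(C=N)cc7[C@H]6CO | intermediate (not isolated)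
29 | ring-D 5-carbaldehyde | Oc1ccc(cc1OC)[C@@H](O)[C@H](CO)Oc4c(OC)cc(cc4OC)[C@@H](O)[C@H](CO)Oc5c(OC)cc(cc5OC)[C@@H]6Oc7c(OC)cc(C=O)cc7[C@H]6CO | intermediate
30 | (triphenylphosphoranylidene)acetaldehyde | O=CC=P(c1ccccc1)(c2ccccc2)c3ccccc3 | starting material
31 | CNP0192639.1 | COc1cc([C@@H](O)[C@H](CO)Oc2c(OC)cc([C@@H](O)[C@H](CO)Oc3c(OC)cc([C@@H]4Oc5c(OC)cc(/C=C/C=O)cc5[C@H]4CO)cc3OC)cc2OC)ccc1O | target

Total step count: 17. Longest linear sequence: 17 steps (from 1).

Steps most likely to fail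

1. Step 11 (the same reaction type recurs in step 14). The aryloxy oxygen may compete for magnesium, so that anti selectivity or facial control erodes, or soft enolisation of the hindered imide may stall. The fallback separates the two centres: C8 by a boron syn-aldol, C7 by oxidation and chelation-controlled reduction. It sets out from 16. Alkylation with (R)-4-benzyl-3-(chloroacetyl)oxazolidin-2-one (the purchasable enantiomer of 17; K2CO3, NaI, acetone) should give the (R)-imide F1. A boron-mediated Evans syn-aldol with 11 (n-Bu2BOTf, i-Pr2NEt, CH2Cl2) should give the (2R,3S) threo adduct F2, in which C8 already has the target configuration. LiBH4 should then give the threo diol F3 with the ring-B phenol freed. DDQ in dioxane should oxidise only the p-hydroxybenzylic alcohol, giving the aryl ketone F4. Reduction under chelation control (Zn(BH4)2, Et2O, −20 °C; Cram-chelate through the α-aryloxy oxygen) should favour the erythro diol trityl ether F5. TFA/MeOH then removes the trityl group and the route is rejoined at 21.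

2. Step 16. The poly-aluminium alkoxide of the hexaol may precipitate and leave the nitrile unreduced, or forcing may over-reduce it. The fallback masks the hydroxyls first and sets out from 27. Per-silylation (TMSCl, imidazole, DMF) should give the hexakis-TMS ether F6. DIBAL-H (1.5 equiv, toluene, −78 °C) followed by 1 M HCl/THF should hydrolyse the aldimine and all silyl ethers together, rejoining the route at 29.

3. Step 3. Fluoride displacement at the doubly ortho-substituted ipso carbon may be slow, and the basic fluoride may isomerise the allyl group to propenyl. The fallback sets out from 4. Tf2O/pyridine should give the aryl triflate F7. Pd-catalysed fluorination ([(cinnamyl)PdCl]2, a bulky biaryl monophosphine, CsF, toluene, 110 °C) should then give 6, where the route is rejoined.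

Further compounds
F1 | step 11 | core aryloxyacetyl (R)-imide (diastereomer of 18) | O=C(COc1c(OC)cc(cc1OC)[C@@H]2Oc3c(OC)cc(C#N)cc3[C@H]2COC(c4ccccc4)(c5ccccc5)c6ccccc6)N7[C@H](Cc8ccccc8)COC7=O
F2 | step 11 | (2R,3S) syn-aldol adduct of F1 and 11 (trityl ether) | CC(=O)Oc1c(OC)cc(cc1OC)[C@H](O)[C@H](C(=O)N2[C@H](Cc3ccccc3)COC2=O)Oc4c(OC)cc(cc4OC)[C@@H]5Oc6c(OC)cc(C#N)cc6[C@H]5COC(c7ccccc7)(c8ccccc8)c9ccccc9
F3 | step 11 | threo (7S,8S) diol trityl ether | Oc1c(OC)cc(cc1OC)[C@H](O)[C@H](CO)Oc4c(OC)cc(cc4OC)[C@@H]5Oc6c(OC)cc(C#N)cc6[C@H]5COC(c7ccccc7)(c8ccccc8)c9ccccc9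
F4 | step 11 | (8S) α-aryloxy-β-hydroxy aryl ketone trityl ether | Oc1c(OC)cc(cc1OC)C(=O)[C@H](CO)Oc4c(OC)cc(cc4OC)[C@@H]5Oc6c(OC)cc(C#N)cc6[C@H]5COC(c7ccccc7)(c8ccccc8)c9ccccc9
F5 | step 11 | erythro (7R,8S) diol trityl ether (trityl ether of 21) | Oc1c(OC)cc(cc1OC)[C@@H](O)[C@H](CO)Oc4c(OC)cc(cc4OC)[C@@H]5Oc6c(OC)cc(C#N)cc6[C@H]5COC(c7ccccc7)(c8ccccc8)c9ccccc9
F6 | step 16 | hexakis-TMS ether of 27 | C[Si](C)(C)Oc1ccc(cc1OC)[C@@H](O[Si](C)(C)C)[C@H](CO[Si](C)(C)C)Oc4c(OC)cc(cc4OC)[C@@H](O[Si](C)(C)C)[C@H](CO[Si](C)(C)C)Oc5c(OC)cc(cc5OC)[C@@H]6Oc7c(OC)cc(C#N)cc7[C@H]6CO[Si](C)(C)C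
F7 | step 3 | 2-allyl-4-cyano-6-methoxyphenyl triflate | N#Cc1cc(CC=C)c(OS(=O)(=O)C(F)(F)F)c(OC)c1
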